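The easy step is the first one: substrate meets partner and gives intermediate A. What counts is what that molecule does next.

| flask | substrate | partner | second reagent | third reagent | time | remark |
|---|---|---|---|---|---|---|
| theta | 10 mM (fed, over 6.0 h) | 1.05 equiv | 1.00 equiv | 0.700 equiv | 15 h | all else is in the flask from the start; the feed brings no volume worth counting |
| delta | 10 mM | 1.05 equiv | 1.00 equiv | 0.700 equiv | 15 h | everything together at the start |
| epsilon | 10 mM | 1.05 equiv | 1.00 equiv (fed, over 6.0 h) | 0.700 equiv | 15 h | all else is in the flask from the start; the feed brings no volume worth counting |

    substrate + partner → intermediate A (k1 = 187 M⁻¹ h⁻¹)
    substrate + target → side product B (k2 = 36.6 M⁻¹ h⁻¹)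
    second reagent + intermediate A → intermediate B (k3 = 159 M⁻¹ h⁻¹)
    third reagent + intermediate B → target (k4 = 107 M⁻¹ h⁻¹)
    intermediate A → side product A (k5 = 1.85 h⁻¹)

- percentages count the substrate that a species holds: one side product B counts as two
- run time (theta): 15 h

- the flask with the highest amount of target, in percent of the substrate charged ("all alike" if they lie within 1.5 percentage points) (theta / delta / epsilon / all alike)
- final target, as a percentage of the substrate charged, in theta
- final target, as a percentage of the substrate charged, in delta
- final target, as a percentage of the substrate charged, in epsilon

We follow one molecule down a ladder of times. In delta, intermediate A falls to side product A with a half-life of 0.37 h, and the second reagent as charged takes it with a half-life of 0.44 h, which is slower. As a lifetime, one over the rate, the two routes together give intermediate A 0.291 h at full charge. The substrate's lifetime against charged partner is 0.509 h, which is longer, so intermediate A meets its fork soon after it forms. Further down stand the half-lives in delta of intermediate B, 0.93 h, and of target against substrate as charged, 1.9 h. Below them come the feed of theta and epsilon, 6.0 h, and the run, 15 h.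

At full charge the capture rate is 1.59 h⁻¹ against a loss rate of 1.85 h⁻¹, a chance of 46.2 %. But each capture spends second reagent, so we take its fraction midway down and get 39.8 %. This is the capture chance, the share of intermediate A that the second reagent takes. In our reckoning it follows how much substrate has passed, not the clock, so feeding substrate in theta leaves it as in delta.

The third reagent, at 0.700 equiv, covers what arrives. Target then loses some to substrate. As a rough allowance we let substrate choose between equal amounts of partner and target, which keeps 83.6 %. That gives 33.3 % for delta and 33.3 % for theta, and our reckoning does not part them.

In epsilon the feed lasts longer than the substrate's life. As a rough choice we read the second reagent at 1.02 h, twice that life, when the feed has brought 17.0 % of it. The chance there is 12.7 %, and target comes to 10.6 %.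

The forecast chose delta, with 23 % for theta, 29 % for delta and 15 % for epsilon, holding that “theta loses more to side product B than delta”. Our figure for theta stands higher.

The simulation gives 30.2 % for theta, 32.7 % for delta and 11.6 % for epsilon, with delta highest.

At the end, second reagent spent, taken over itself plus side product A, comes to 40.6 % in theta and 40.5 % in delta, against our capture chance of 39.8 %. In epsilon the loss of intermediate A to side product A is the main reason for the low yield: with that step struck out, target rises from 11.6 % to 62.9 %.

Take the neighbour of epsilon with 0.400 equiv of second reagent. The feed now brings less in the same time, so the chance falls to 5.51 % and target should be 4.61 %. The simulation gives 5.51 %.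

(The numbers are made up; the rest is arithmetic.)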